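**Retrosynthetic overview**
- The methoxyquinone comes from para-oxidation of 6-methoxy-3-methyl-2-pentacosylphenol in the last step. The only ring is the benzene ring bought with isovanillin, so no ring is built.
- The saturated C25 chain comes from (E)-1-arylpentacos-1-en-3-one: tosylhydrazone, reductive alkene transposition, then a hydrogenation that also removes the O-benzyl group.
- Key C–C bond (chain C1–C2): crossed aldol (Claisen–Schmidt) condensation of 2-(benzyloxy)-3-methoxy-6-methylbenzaldehyde with tetracosan-2-one.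
- The aldehyde comes from isovanillin (CHO to CH3, ortho-formylation, benzylation). The ketone comes from 1-bromodocosane (Grignard) and N-methoxy-N-methylacetamide.

Assumption: the SMILES holds no stereocentre and no stereogenic double bond, so the target is achiral and needs no enantiocontrol; the side chain is read as unbranched pentacosyl (C25).

**Step 1**
Reactants: 1 isovanillin (3-hydroxy-4-methoxybenzaldehyde)
Product: 3 2-methoxy-5-methylphenol, via isovanillyl alcohol 2 (not isolated)
Conditions: H2 (4 atm), 10% Pd/C, AcOH, 40 °C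
Reagents that add atoms: none
Why: Catalytic hydrogenation gives the p-methoxy-activated benzylic alcohol, which undergoes benzylic hydrogenolysis in AcOH to the methyl group while phenol, ether and ring stay untouched; no stereocentre is formed.

**Step 2**
Reactants: 3 2-methoxy-5-methylphenol
Product: 5 2-hydroxy-3-methoxy-6-methylbenzaldehyde, via hydroxymethyl phenol 4 (not isolated)
Conditions: MgCl2 (2 equiv), Et3N (3 equiv), (CH2O)n (6 equiv), MeCN, reflux; 1 M HCl
Reagents that add atoms: paraformaldehyde (reacts as formaldehyde), C=O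
Why: In this Casnati–Skattebøl magnesium-mediated ortho-formylation the Mg phenoxide delivers formaldehyde only to the single free ortho carbon (C6, the same substitution pattern as thymol), and a second formaldehyde oxidises the hydroxymethyl phenoxide by an Oppenauer-type hydride shift.

**Step 3**
Reactants: 5 2-hydroxy-3-methoxy-6-methylbenzaldehyde
Product: 6 2-(benzyloxy)-3-methoxy-6-methylbenzaldehyde
Conditions: BnBr (1.2 equiv), K2CO3, DMF, 60 °C
Reagents that add atoms: benzyl bromide, BrCc1ccccc1
Why: Williamson ether synthesis masks the phenol, which would otherwise deactivate the aldehyde as its phenoxide and cyclise onto later carbonyl intermediates; benzyl is base-stable and is removed without an extra step in step 8.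

**Step 4**
Reactants: 7 1-bromodocosane; 8 N-methoxy-N-methylacetamide
Product: 11 tetracosan-2-one, via docosylmagnesium bromide 9 (not isolated), via magnesium hemiaminal chelate 10 (not isolated)
Conditions: Mg, cat. I2, THF, 50 °C; then 8, 0 °C to rt; 1 M HCl
Reagents that add atoms: none
Why: Grignard formation followed by Weinreb ketone synthesis stops cleanly at the ketone, because the chelated tetrahedral adduct survives until the acidic work-up.

**Step 5**
Reactants: 6 2-(benzyloxy)-3-methoxy-6-methylbenzaldehyde (1.1 equiv); 11 tetracosan-2-one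
Product: 13 (E)-1-[2-(benzyloxy)-3-methoxy-6-methylphenyl]pentacos-1-en-3-one, via racemic aldol adduct 12 (not isolated)
Conditions: KOH (0.5 equiv), EtOH–THF 1:1, 50 °C
Reagents that add atoms: none
Why: In this base-mediated Claisen–Schmidt crossed aldol condensation the aldehyde cannot enolise, the methyl ketone reacts productively only through its CH3 enolate (aldols at the internal CH2 revert), and irreversible E1cB dehydration erases the racemic carbinol centre and gives the thermodynamic E-enone.

**Step 6**
Reactants: 13 (E)-enone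
Product: 14 tosylhydrazone of 13
Conditions: TsNHNH2 (1.2 equiv), cat. AcOH, EtOH–THF, 60 °C
Reagents that add atoms: p-toluenesulfonyl hydrazide, Cc1ccc(cc1)S(=O)(=O)NN
Why: Hydrazone condensation at the unhindered ketone carbonyl is fast and the product crystallises; the C=N geometry does not matter for the next step.

**Step 7**
Reactants: 14 tosylhydrazone
Product: 17 2-(benzyloxy)-1-methoxy-4-methyl-3-[(2E)-pentacos-2-en-1-yl]benzene, via N-boryl tosylhydrazine 15 (not isolated), via allylic diazene 16 (not isolated)
Conditions: catecholborane (1.5 equiv), CHCl3, −10 to 0 °C; then NaOAc·3H2O (3 equiv), reflux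
Reagents that add atoms: none
Why: In this Kabalka variant of the Caglioti/Hutchins tosylhydrazone reduction, 1,2-hydride delivery to C=N, loss of sulfinate and retro-ene extrusion of N2 from the allylic diazene remove the oxygen function with alkene transposition; the transient stereocentre vanishes and any alkene isomer or alkane converges in step 8.

**Step 8**
Reactants: 17 alkene (passed through silica first to remove sulfur traces)
Product: 19 6-methoxy-3-methyl-2-pentacosylphenol, via saturated benzyl ether 18 (not isolated)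
Conditions: H2 (1–3 atm), 10% Pd/C, EtOAc–EtOH, 40 °C
Reagents that add atoms: none
Why: Heterogeneous hydrogenation saturates the disubstituted alkene, and the same catalyst hydrogenolyses the benzyl ether, so chain and free phenol are obtained in one operation.

**Step 9**
Reactants: 19 6-methoxy-3-methyl-2-pentacosylphenol
Product: 20 5-methoxy-2-methyl-3-pentacosylcyclohexa-2,5-diene-1,4-dione (2-methoxy-5-methyl-6-pentacosyl-1,4-benzoquinone)
Conditions: O2 (1 atm), Co(salen) (salcomine, 10 mol %), DMF–CH2Cl2 2:1, 30 °C
Reagents that add atoms: dioxygen, O=O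
Why: In the Co(salen)-catalysed aerobic phenol oxidation the phenoxyl radical is trapped by the cobalt–superoxo species at the only open activated position, the para carbon (both ortho sites are blocked, as in the 2,3,6-trimethylphenol case), which gives the p-quinone and water.

**Compound list**
1 | isovanillin (3-hydroxy-4-methoxybenzaldehyde) | COc1ccc(C=O)cc1O | starting material
2 | isovanillyl alcohol (5-(hydroxymethyl)-2-methoxyphenol) | COc1ccc(CO)cc1O | intermediate
3 | 2-methoxy-5-methylphenol | COc1ccc(C)cc1O | intermediate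
4 | 2-(hydroxymethyl)-6-methoxy-3-methylphenol (present as Mg salt) | COc1ccc(C)c(CO)c1O | intermediate
5 | 2-hydroxy-3-methoxy-6-methylbenzaldehyde | COc1ccc(C)c(C=O)c1O | intermediate
6 | 2-(benzyloxy)-3-methoxy-6-methylbenzaldehyde | COc1ccc(C)c(C=O)c1OCc1ccccc1 | intermediate
7 | 1-bromodocosane | CCCCCCCCCCCCCCCCCCCCCCBr | starting material
8 | N-methoxy-N-methylacetamide | CC(=O)N(C)OC | starting material
9 | docosylmagnesium bromide | CCCCCCCCCCCCCCCCCCCCCC[Mg]Br | intermediate
10 | bromomagnesium 2-[methoxy(methyl)amino]tetracosan-2-olate (chelated tetrahedral adduct) | CCCCCCCCCCCCCCCCCCCCCCC(C)(O[Mg]Br)N(C)OC | intermediate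
11 | tetracosan-2-one | CCCCCCCCCCCCCCCCCCCCCCC(C)=O | intermediate
12 | rac-1-[2-(benzyloxy)-3-methoxy-6-methylphenyl]-1-hydroxypentacosan-3-one | CCCCCCCCCCCCCCCCCCCCCCC(=O)CC(O)c1c(C)ccc(OC)c1OCc1ccccc1 | intermediate
13 | (E)-1-[2-(benzyloxy)-3-methoxy-6-methylphenyl]pentacos-1-en-3-one | CCCCCCCCCCCCCCCCCCCCCCC(=O)/C=C/c1c(C)ccc(OC)c1OCc1ccccc1 | intermediate
14 | N'-{(1E)-1-[2-(benzyloxy)-3-methoxy-6-methylphenyl]pentacos-1-en-3-ylidene}-4-methylbenzenesulfonohydrazide (C=N isomers) | CCCCCCCCCCCCCCCCCCCCCCC(/C=C/c1c(C)ccc(OC)c1OCc1ccccc1)=NNS(=O)(=O)c1ccc(C)cc1 | intermediate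
15 | racemic N-(1,3,2-benzodioxaborol-2-yl) allylic tosylhydrazine from 14 | CCCCCCCCCCCCCCCCCCCCCCC(/C=C/c1c(C)ccc(OC)c1OCc1ccccc1)N(NS(=O)(=O)c1ccc(C)cc1)B1Oc2ccccc2O1 | intermediate
16 | racemic {(1E)-1-[2-(benzyloxy)-3-methoxy-6-methylphenyl]pentacos-1-en-3-yl}diazene | CCCCCCCCCCCCCCCCCCCCCCC(/C=C/c1c(C)ccc(OC)c1OCc1ccccc1)N=N | intermediate
17 | 2-(benzyloxy)-1-methoxy-4-methyl-3-[(2E)-pentacos-2-en-1-yl]benzene | CCCCCCCCCCCCCCCCCCCCCC/C=C/Cc1c(C)ccc(OC)c1OCc1ccccc1 | intermediate
18 | 2-(benzyloxy)-1-methoxy-4-methyl-3-pentacosylbenzene | CCCCCCCCCCCCCCCCCCCCCCCCCc1c(C)ccc(OC)c1OCc1ccccc1 | intermediate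
19 | 6-methoxy-3-methyl-2-pentacosylphenol | CCCCCCCCCCCCCCCCCCCCCCCCCc1c(C)ccc(OC)c1O | intermediate
20 | 5-methoxy-2-methyl-3-pentacosylcyclohexa-2,5-diene-1,4-dione (achiral) | CCCCCCCCCCCCCCCCCCCCCCCCCC1=C(C)C(=O)C=C(OC)C1=O | target

**Step count**
- Total step count: 9.
- Longest linear sequence: 8 (steps 1, 2, 3, 5, 6, 7, 8, 9 from isovanillin). The ketone arm is step 4 plus steps 5–9.

**Three steps most likely to fail**

**Step 5.** The aldehyde is di-ortho-substituted and electron-rich, and the ketone is waxy. Conversion may stall, and some reaction at the internal CH2 or Michael addition to 13 may intrude.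
The fallback sets out from 6 and comes back at 13. The lithium enolate of 8 (LDA, THF, −78 °C) is small, soluble and can enolise at one carbon only. It is added to 6 in a directed aldol addition to give racemic 3-[2-(benzyloxy)-3-methoxy-6-methylphenyl]-3-hydroxy-N-methoxy-N-methylpropanamide F1. Acid-catalysed dehydration (cat. TsOH, toluene, 80 °C) gives (E)-3-[2-(benzyloxy)-3-methoxy-6-methylphenyl]-N-methoxy-N-methylprop-2-enamide F2. 1,2-Addition of the Grignard reagent 9 (THF, 0 °C) to this unsaturated Weinreb amide then delivers 13.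

**Step 7.** Hydride delivery to the conjugated tosylhydrazone may be incomplete, or the hydrazone may cyclise to a pyrazoline on heating.
The fallback sets out from 13 and comes back at 18, using radical deoxygenation in place of diazene chemistry. The C=C bond alone is hydrogenated (H2, Pd/C poisoned with Ph2S, which keeps the benzyl ether) to give 1-[2-(benzyloxy)-3-methoxy-6-methylphenyl]pentacosan-3-one F3. NaBH4 (THF–MeOH) gives racemic 1-[2-(benzyloxy)-3-methoxy-6-methylphenyl]pentacosan-3-ol F4. NaH, CS2, then MeI give its O-alkyl S-methyl dithiocarbonate (xanthate) F5. Barton–McCombie reduction (Bu3SnH, AIBN, toluene, reflux) gives 18, which is purified and debenzylated to 19 under the conditions of step 8.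

**Step 9.** The substrate is very lipophilic, and the phenoxyl radical can couple to diphenoquinone-type dimers or the catalyst can deactivate.
The fallback sets out from 19 and comes back at 20. The para oxygen is introduced through carbon. Duff formylation (hexamethylenetetramine, TFA, reflux; aq. acid) can only go para and gives 4-hydroxy-5-methoxy-2-methyl-3-pentacosylbenzaldehyde F6. Dakin oxidation (H2O2, aq. NaOH–THF, under N2) gives 2-methoxy-5-methyl-6-pentacosylbenzene-1,4-diol F7. Mild oxidation (Ag2O, Et2O, or FeCl3) gives 20.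

**Further compounds**
F1 | step 5 | rac-3-[2-(benzyloxy)-3-methoxy-6-methylphenyl]-3-hydroxy-N-methoxy-N-methylpropanamide | CON(C)C(=O)CC(O)c1c(C)ccc(OC)c1OCc1ccccc1
F2 | step 5 | (E)-3-[2-(benzyloxy)-3-methoxy-6-methylphenyl]-N-methoxy-N-methylprop-2-enamide | CON(C)C(=O)/C=C/c1c(C)ccc(OC)c1OCc1ccccc1
F3 | step 7 | 1-[2-(benzyloxy)-3-methoxy-6-methylphenyl]pentacosan-3-one | CCCCCCCCCCCCCCCCCCCCCCC(=O)CCc1c(C)ccc(OC)c1OCc1ccccc1
F4 | step 7 | rac-1-[2-(benzyloxy)-3-methoxy-6-methylphenyl]pentacosan-3-ol | CCCCCCCCCCCCCCCCCCCCCCC(O)CCc1c(C)ccc(OC)c1OCc1ccccc1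
F5 | step 7 | rac-O-{1-[2-(benzyloxy)-3-methoxy-6-methylphenyl]pentacosan-3-yl} S-methyl dithiocarbonate | CCCCCCCCCCCCCCCCCCCCCCC(CCc1c(C)ccc(OC)c1OCc1ccccc1)OC(=S)SC
F6 | step 9 | 4-hydroxy-5-methoxy-2-methyl-3-pentacosylbenzaldehyde | CCCCCCCCCCCCCCCCCCCCCCCCCc1c(C)c(C=O)cc(OC)c1O
F7 | step 9 | 2-methoxy-5-methyl-6-pentacosylbenzene-1,4-diol | CCCCCCCCCCCCCCCCCCCCCCCCCc1c(C)c(O)cc(OC)c1O
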